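The route rests on cutting the bond between the alkene carbon that carries CH2OH (C-2 of the propenol chain) and the cresol ring carbon ortho to the phenol. The key step is a one-pot syn-hydroboration/Suzuki–Miyaura coupling that exploits the enol-ether oxygen on C-3: in the alkynyl-ether precursor this oxygen polarises the C-2≡C-3 triple bond, so boron adds to C-2 and hydrogen to C-3 from the same face, and palladium then replaces boron by the cresol ring with retention. One operation thus joins both halves and fixes the Z-trisubstituted O–CH=C(aryl)–CH2O unit. The precursor is the silyl-protected 3-alkoxyprop-2-yn-1-ol built from (S)-encecalol, trichloroethylene and formaldehyde.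

Key step: step 4

Remark on the chemistry: precocene I (1) and 2-bromo-5-methylphenol (8) are taken as commercial. From 3 onward every compound carries a doubly activated benzylic C–O bond, and 10 and 11 an enol ether next to a free phenol. All work-ups are therefore buffered at pH ≥ 7 and chromatography uses triethylamine-deactivated silica. Alkynyl ether 7 is kept below about 30 °C and used promptly.

Step 1
Reactants: 1 precocene I (7-methoxy-2,2-dimethyl-2H-chromene)
Product: 2 encecalin (1-(7-methoxy-2,2-dimethyl-2H-chromen-6-yl)ethan-1-one)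
Conditions: AcCl, SnCl4 (1.1 equiv), CH2Cl2, −78 → −30 °C; cold aq. NaHCO3
Reagents that add atoms: acetyl chloride CC(=O)Cl
Why: Friedel–Crafts acylation: C-6 is para to the ring oxygen and ortho to the methoxy group and is the least hindered activated ring position, so the preformed acylium complex should react there at low temperature faster than at C-8 or at the neopentyl-like C-3 of the C3=C4 alkene.

Step 2
Reactants: 2 encecalin
Product: 3 (S)-encecalol ((1S)-1-(7-methoxy-2,2-dimethyl-2H-chromen-6-yl)ethan-1-ol)
Conditions: H2 (8 atm), trans-RuCl2[(R)-xylbinap][(R)-daipen] (0.2 mol %), KOtBu (2 mol %), iPrOH, 25 °C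
Reagents that add atoms: none
Why: Noyori asymmetric hydrogenation: the (R)-XylBINAP/(R)-DAIPEN ruthenium hydride should deliver hydride to the Re face of the aryl methyl ketone through the outer-sphere Ru–H/N–H pathway, which sets the (S)-carbinol centre under catalyst control and does not reduce the C3=C4 alkene.

Step 3
Reactants: 3 (S)-encecalol
Product: 7 silyl-protected alkynyl ether tert-butyl({3-[(1S)-1-(7-methoxy-2,2-dimethyl-2H-chromen-6-yl)ethoxy]prop-2-yn-1-yl}oxy)dimethylsilane, via dichlorovinyl ether 4 (not isolated), via lithium alkoxyacetylide 5 (not isolated), via lithium propargylic alkoxide 6 (not isolated)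
Conditions: KH, THF, 0 °C; Cl2C=CHCl, −50 °C → rt; n-BuLi (2.2 equiv), −78 → −40 °C; (CH2O)n, −40 °C → rt; TBSCl, DMAP (cat.), rt; aq. NaHCO3
Reagents that add atoms: trichloroethylene ClC=C(Cl)Cl; formaldehyde (as paraformaldehyde) C=O; tert-butyldimethylsilyl chloride CC(C)(C)[Si](C)(C)Cl
Why: Alkynyl ether synthesis from trichloroethylene, then acetylide hydroxymethylation and O-silylation: the potassium alkoxide of 3 adds to dichloroacetylene formed in situ, n-BuLi converts the dichlorovinyl ether by dehydrochlorination and Cl/Li exchange into the lithium alkoxyacetylide, this adds to formaldehyde and the alkoxide is capped as the TBS ether, all without breaking the carbinol C–O bond so that the (S) centre is retained.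

Step 4
Reactants: 7 silyl-protected alkynyl ether; 8 2-bromo-5-methylphenol
Product: 10 TBS ether of the target 2-[(1Z)-3-{[tert-butyl(dimethyl)silyl]oxy}-1-[(1S)-1-(7-methoxy-2,2-dimethyl-2H-chromen-6-yl)ethoxy]prop-1-en-2-yl]-5-methylphenol, via alkenyl-9-BBN 9 (not isolated)
Conditions: 9-BBN-H (1.05 equiv), THF, 0 °C → rt; then 8, SPhos Pd G3 (3 mol %), 3 M aq. K3PO4, THF, 45 °C
Reagents that add atoms: none
Why: One-pot alkyne hydroboration/Suzuki–Miyaura coupling, the reaction type by which (2-alkoxyvinyl)boranes made from alkoxyalkynes are joined to aryl halides. 9-BBN should add across the triple bond of 7 through a four-centre syn transition state with boron on C-2 and hydride on the oxygen-bearing C-3, because the ether oxygen makes C-2 the nucleophilic and C-3 the cation-stabilising terminus, so that 9 carries boron cis to the new hydrogen. Oxidative addition of Pd(0) into the C–Br bond of 8, base-assisted transfer of the alkenyl group from boron with retention and reductive elimination should then form the bond between C-2 and the ring carbon ortho to the phenol. No ring is closed and no stereocentre is created; the Z geometry (ether oxygen cis to CH2OSi and trans to the aryl ring) follows from syn addition plus retention, and the (S)-benzylic ether is not touched under these non-acidic conditions. The step needs regioselectivity (secured by the alkynyl-ether polarisation), chemoselectivity over the hindered chromene C3=C4 alkene (bulky borane, one equivalent, low temperature) and tolerance of the free phenol (present as phenoxide in aqueous phosphate, which also holds back protodeboronation).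

Step 5
Reactants: 10 TBS ether of the target
Product: 11 target 2-[(1Z)-3-hydroxy-1-[(1S)-1-(7-methoxy-2,2-dimethyl-2H-chromen-6-yl)ethoxy]prop-1-en-2-yl]-5-methylphenol
Conditions: TBAF, THF, 0 °C → rt; pH 7 buffer
Reagents that add atoms: none
Why: Fluoride-mediated desilylation: fluoride should cleave the primary TBS ether under basic, non-acidic conditions that leave the enol ether, its Z geometry, the benzylic ether and the free phenol unchanged.

Compound list
1 | precocene I, 7-methoxy-2,2-dimethyl-2H-chromene | COc1ccc2C=CC(C)(C)Oc2c1 | starting material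
2 | encecalin, 1-(7-methoxy-2,2-dimethyl-2H-chromen-6-yl)ethan-1-one | COc1cc2c(cc1C(C)=O)C=CC(C)(C)O2 | intermediate
3 | (S)-encecalol, (1S)-1-(7-methoxy-2,2-dimethyl-2H-chromen-6-yl)ethan-1-ol | COc1cc2c(cc1[C@H](C)O)C=CC(C)(C)O2 | intermediate
4 | 6-[(1S)-1-{[(E)-1,2-dichloroethenyl]oxy}ethyl]-7-methoxy-2,2-dimethyl-2H-chromene | COc1cc2c(cc1[C@H](C)O/C(Cl)=C\Cl)C=CC(C)(C)O2 | intermediate (not isolated)
5 | lithium 2-[(1S)-1-(7-methoxy-2,2-dimethyl-2H-chromen-6-yl)ethoxy]ethynide | COc1cc2c(cc1[C@H](C)OC#C[Li])C=CC(C)(C)O2 | intermediate (not isolated)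
6 | lithium 3-[(1S)-1-(7-methoxy-2,2-dimethyl-2H-chromen-6-yl)ethoxy]prop-2-yn-1-olate | COc1cc2c(cc1[C@H](C)OC#CCO[Li])C=CC(C)(C)O2 | intermediate (not isolated)
7 | tert-butyl({3-[(1S)-1-(7-methoxy-2,2-dimethyl-2H-chromen-6-yl)ethoxy]prop-2-yn-1-yl}oxy)dimethylsilane | COc1cc2c(cc1[C@H](C)OC#CCO[Si](C)(C)C(C)(C)C)C=CC(C)(C)O2 | intermediate
8 | 2-bromo-5-methylphenol | Cc1ccc(Br)c(O)c1 | starting material
9 | 9-[(1Z)-3-{[tert-butyl(dimethyl)silyl]oxy}-1-[(1S)-1-(7-methoxy-2,2-dimethyl-2H-chromen-6-yl)ethoxy]prop-1-en-2-yl]-9-borabicyclo[3.3.1]nonane | COc1cc2c(cc1[C@H](C)O/C=C(\CO[Si](C)(C)C(C)(C)C)B1C3CCCC1CCC3)C=CC(C)(C)O2 | intermediate (not isolated)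
10 | 2-[(1Z)-3-{[tert-butyl(dimethyl)silyl]oxy}-1-[(1S)-1-(7-methoxy-2,2-dimethyl-2H-chromen-6-yl)ethoxy]prop-1-en-2-yl]-5-methylphenol | COc1cc2c(cc1[C@H](C)O/C=C(\CO[Si](C)(C)C(C)(C)C)c1ccc(C)cc1O)C=CC(C)(C)O2 | intermediate
11 | 2-[(1Z)-3-hydroxy-1-[(1S)-1-(7-methoxy-2,2-dimethyl-2H-chromen-6-yl)ethoxy]prop-1-en-2-yl]-5-methylphenol | COc1cc2c(cc1[C@H](C)O/C=C(\CO)c1ccc(C)cc1O)C=CC(C)(C)O2 | target

Total step count: 5.
Longest linear sequence: 5 steps (1 → 2 → 3 → 7 → 10 → 11); 8 enters at step 4.

Steps most likely to fail

Step 4 (key step). Boron may be delivered to the wrong alkyne carbon or to the chromene alkene. The alkenylborane may lose silanolate by β-elimination to an alkoxyallene, or be protonated off before transmetalation. The fallback reverses the polarity of the coupling so that no boron sits next to the silyloxymethyl group. It sets out from 7: syn-hydrozirconation with Cp2Zr(H)Cl (THF, rt) and iodinolysis (I2, −78 °C) should give the (E)-vinyl iodide F1, with iodine cis to the vinylic hydrogen. Suzuki–Miyaura coupling of F1 with commercial (2-hydroxy-4-methylphenyl)boronic acid (Pd(dppf)Cl2, aq. K3PO4, THF, 45 °C) should then form the same C-2–aryl bond with retention and come back to the route at 10.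

Step 3. The alkoxide/dichloroacetylene stage may fail on this hindered, ionisable carbinol. Configuration may be lost by ionisation of the doubly activated benzylic C–O bond. The benzylic alkynyl ether may rearrange sigmatropically or fragment on warming, and ring lithiation may compete. The fallback reaches the lithium alkoxyacetylide by formate dibromomethylenation instead. It sets out from 3: formylation (acetic formic anhydride, pyridine, 0 °C) should give the formate F2. Ramirez-type olefination of the formate carbonyl (CBr4, PPh3, Et3N, CH2Cl2, 0 °C) should give the 2,2-dibromovinyl ether F3. Treatment of F3 with n-BuLi (2 equiv, −78 °C), then paraformaldehyde and TBSCl as in the main route, should come back at 7.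

Step 1. The acylium ion may attack the electron-rich C3=C4 double bond, and the Lewis acid may oligomerise the chromene, in competition with ring acylation. The fallback uses a much weaker electrophile and builds the acetyl group in two stages. It sets out from 1: Vilsmeier–Haack formylation (POCl3, DMF, 0 °C → rt) should give the 6-carbaldehyde F4. Addition of MeMgBr (THF, 0 °C) should give the racemic carbinol F5. Oxidation of F5 with MnO2 (CH2Cl2, rt) should come back to the route at 2.

Further compounds
F1 | step 4 | tert-butyl({(2E)-2-iodo-3-[(1S)-1-(7-methoxy-2,2-dimethyl-2H-chromen-6-yl)ethoxy]prop-2-en-1-yl}oxy)dimethylsilane | COc1cc2c(cc1[C@H](C)O/C=C(\CO[Si](C)(C)C(C)(C)C)I)C=CC(C)(C)O2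
F2 | step 3 | (1S)-1-(7-methoxy-2,2-dimethyl-2H-chromen-6-yl)ethyl formate | COc1cc2c(cc1[C@H](C)OC=O)C=CC(C)(C)O2
F3 | step 3 | 6-{(1S)-1-[(2,2-dibromoethenyl)oxy]ethyl}-7-methoxy-2,2-dimethyl-2H-chromene | COc1cc2c(cc1[C@H](C)OC=C(Br)Br)C=CC(C)(C)O2
F4 | step 1 | 7-methoxy-2,2-dimethyl-2H-chromene-6-carbaldehyde | COc1cc2c(cc1C=O)C=CC(C)(C)O2
F5 | step 1 | racemic 1-(7-methoxy-2,2-dimethyl-2H-chromen-6-yl)ethan-1-ol | COc1cc2c(cc1C(C)O)C=CC(C)(C)O2
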